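**Retrosynthetic overview**

1. The target is (3S,6R)-3-tigloyloxy-13-acetoxygermacra-1(10)Z,4E,7(11)-trien-12,6-olide (germacrane numbering: ten-membered ring C1–C10, lactone oxygen on C6, lactone carbonyl C12, acetoxymethyl C13); the tiglate and the acetate are attached last.
2. Key disconnection C2–C3: inside the ten-membered ring the atoms O–C3–C2–C1=C10(CH3) form a homoallylic alcohol (allylic carbinol C3, allylic CH2 C2, trisubstituted olefin C1=C10). This is the retron of an allylboration with 1,3-transposition, so an open-chain C3 enal carrying a tertiary allyl boronate at C10 closes the ring, sets C3 and creates the Z olefin in one operation.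
3. The boronate comes from a (Z)-allylic carbonate by enantioselective copper-catalysed SN2′ borylation; the enal is carried as its dimethyl acetal and unmasked in the key step.
4. The butenolide is assembled in one operation from an (R)-propargylic alcohol (C6 set by asymmetric alkynylation of an E-enal), a homoallylic Grignard reagent and CO2 (anti-carbomagnesiation, carboxylation, lactonisation).
5. Ring order: butenolide first (step 10), ten-membered carbocycle second (step 14).

Key step: step 14

Assumption: (S,S)-ProPhenol (step 9) is taken to give the (R)-carbinol and the chosen antipode of the chiral NHC ligand (step 13) the (R)-boronate; if either sense is the opposite, the antipodal ligand is used.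

**Route**

Step 1
Reactants: 1 tert-butyl(but-3-yn-1-yloxy)dimethylsilane
Product: 2 methyl 5-[(tert-butyldimethylsilyl)oxy]pent-2-ynoate
Conditions: n-BuLi, THF, −78 °C; ClCO2Me, −78 → 0 °C
Reagents that add atoms: methyl chloroformate, COC(=O)Cl
Why: C-acylation of the lithium acetylide with a chloroformate is the standard route to 2-alkynoates.

Step 2
Reactants: 2 methyl 5-[(tert-butyldimethylsilyl)oxy]pent-2-ynoate
Product: 3 methyl (2Z)-5-[(tert-butyldimethylsilyl)oxy]-3-methylpent-2-enoate
Conditions: MeLi (2.4 equiv), CuI (1.2 equiv), THF, 0 °C; then 2, −78 °C; AcOH, −78 °C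
Reagents that add atoms: lithium dimethylcuprate (from MeLi and CuI), [Li+].C[Cu-]C
Why: syn-carbocupration of the 2-alkynoate with a Gilman reagent and cold protonation should place the methyl group cis to hydrogen, so chain and ester are cis and the Z geometry of the later C1=C10 unit is fixed.

Step 3
Reactants: 3 methyl (2Z)-5-[(tert-butyldimethylsilyl)oxy]-3-methylpent-2-enoate
Product: 4 methyl (2Z)-5-bromo-3-methylpent-2-enoate
Conditions: Ph3PBr2, CH2Cl2, 0 → 23 °C
Reagents that add atoms: triphenylphosphine dibromide, BrP(Br)(c1ccccc1)(c1ccccc1)c1ccccc1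
Why: triphenylphosphine dibromide converts a primary silyl ether directly into the bromide under neutral conditions, which avoids the free 5-hydroxy ester that would lactonise.

Step 4
Reactants: 4 methyl (2Z)-5-bromo-3-methylpent-2-enoate
Product: 5 (2Z)-5-bromo-3-methylpent-2-en-1-ol
Conditions: i-Bu2AlH (2.2 equiv), CH2Cl2, −78 °C; aq. potassium sodium tartrate
Reagents that add atoms: none
Why: 1,2-reduction of the enoate with i-Bu2AlH at −78 °C should give the allylic alcohol without touching the primary bromide or the olefin geometry.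

Step 5
Reactants: 5 (2Z)-5-bromo-3-methylpent-2-en-1-ol
Product: 6 {[(2Z)-5-bromo-3-methylpent-2-en-1-yl]oxy}triethylsilane
Conditions: TESCl, imidazole, CH2Cl2, 0 °C
Reagents that add atoms: chlorotriethylsilane, CC[Si](Cl)(CC)CC
Why: silylation under mild base gives an ether that survives Grignard formation and can later be removed selectively beside a TBS ether.

Step 6
Reactants: 7 1,1-dimethoxypropan-2-one; 8 triethyl phosphonoacetate
Product: 9 ethyl (2E)-4,4-dimethoxy-3-methylbut-2-enoate
Conditions: NaH, THF, 0 → 23 °C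
Reagents that add atoms: none
Why: Horner–Wadsworth–Emmons olefination of the methyl ketone should place the ester trans to the bulkier dimethoxymethyl group (E olefin of the later C4=C5 unit), any Z isomer being removed by chromatography.

Step 7
Reactants: 9 ethyl (2E)-4,4-dimethoxy-3-methylbut-2-enoate
Product: 10 (2E)-4,4-dimethoxy-3-methylbut-2-en-1-ol
Conditions: i-Bu2AlH (2.2 equiv), CH2Cl2, −78 °C; aq. potassium sodium tartrate
Reagents that add atoms: none
Why: ester reduction with i-Bu2AlH leaves the acetal and the olefin geometry untouched.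

Step 8
Reactants: 10 (2E)-4,4-dimethoxy-3-methylbut-2-en-1-ol
Product: 11 (2E)-4,4-dimethoxy-3-methylbut-2-enal
Conditions: MnO2, CH2Cl2, 23 °C
Reagents that add atoms: none
Why: MnO2 oxidises allylic alcohols selectively to enals under neutral conditions, so neither the acetal nor the E geometry should be affected.

Step 9
Reactants: 11 (2E)-4,4-dimethoxy-3-methylbut-2-enal; 12 tert-butyldimethyl(prop-2-yn-1-yloxy)silane
Product: 13 (4R,5E)-1-[(tert-butyldimethylsilyl)oxy]-7,7-dimethoxy-6-methylhept-5-en-2-yn-4-ol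
Conditions: (S,S)-ProPhenol (10 mol%), Me2Zn (3 equiv), Ph3PO (20 mol%), toluene, 0 °C; then H2O
Reagents that add atoms: none
Why: zinc–ProPhenol-catalysed asymmetric alkynylation of an α,β-unsaturated aldehyde should set the C6 carbinol centre (R) by catalyst-controlled facial delivery of the alkynylzinc.

Step 10
Reactants: 13 (4R,5E)-1-[(tert-butyldimethylsilyl)oxy]-7,7-dimethoxy-6-methylhept-5-en-2-yn-4-ol; 6 {[(2Z)-5-bromo-3-methylpent-2-en-1-yl]oxy}triethylsilane
Product: 17 (5R)-butenolide carrying the CH2OTBS group on C11 and the TES-protected chain on C7 and the acetal side chain on C6 (full name in the list), via Grignard reagent 14 (not isolated), via alkenylmagnesium chelate 15 (not isolated), via hydroxy acid 16 (not isolated)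
Conditions: 6, Mg, THF, 35 °C (gives 14); 13, i-PrMgCl (1.0 equiv), THF, −20 °C; then 14 (2.2 equiv), CuI (10 mol%), −20 → 23 °C; CO2 (gas), −20 → 23 °C; AcOH, THF/H2O, 0 °C
Reagents that add atoms: carbon dioxide, O=C=O
Why: copper-assisted anti-carbomagnesiation of the propargylic magnesium alkoxide should deliver the alkyl group to the alkyne carbon next to the carbinol and magnesium to the distal carbon cis to oxygen, so that carboxylation and lactonisation give the tetrasubstituted butenolide with C6 untouched.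

Step 11
Reactants: 17 (5R)-butenolide with TES and TBS ethers
Product: 18 (5R)-butenolide with free allylic alcohol at C2 (full name in the list)
Conditions: PPTS (10 mol%), MeOH, 0 °C
Reagents that add atoms: none
Why: acid-catalysed methanolysis cleaves the primary triethylsilyl ether much faster than the TBS ether, and the dimethyl acetal is unchanged by exchange with methanol.

Step 12
Reactants: 18 (5R)-butenolide with free allylic alcohol
Product: 19 (Z)-allylic methyl carbonate of 18 (full name in the list)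
Conditions: ClCO2Me, pyridine, CH2Cl2, 0 °C
Reagents that add atoms: methyl chloroformate, COC(=O)Cl
Why: acylation of the primary allylic alcohol gives the carbonate leaving group needed for copper-catalysed allylic substitution.

Step 13
Reactants: 19 (Z)-allylic methyl carbonate
Product: 20 tertiary (R)-allyl pinacol boronate at C10 (full name in the list)
Conditions: Cu(OTf)2 (5 mol%), chiral sulfonate-bearing imidazolinium salt (6 mol%), NaOMe (30 mol%), B2pin2 (1.5 equiv), DME, −30 °C
Reagents that add atoms: bis(pinacolato)diboron, CC1(C)OB(OC1(C)C)B1OC(C)(C)C(C)(C)O1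
Why: NHC–copper-catalysed enantioselective SN2′ substitution of a γ,γ-disubstituted allylic carbonate with B2pin2 should put boron on C10 with allylic transposition, the chiral ligand fixing the (R) configuration of the boron-bearing quaternary centre.

Step 14
Reactants: 20 tertiary (R)-allyl pinacol boronate with dimethyl acetal
Product: 23 (6Z,9S,10E,11aR)-3-{[(tert-butyldimethylsilyl)oxy]methyl}-9-hydroxy-6,10-dimethyl-4,5,8,9-tetrahydrocyclodeca[b]furan-2(11aH)-one, via enal boronate 21 (not isolated), via macrocyclic borate 22 (not isolated)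
Conditions: PPTS (2 equiv), THF/H2O (10:1), 0.002 M, 23 → 45 °C; aq. NaHCO3
Reagents that add atoms: water, O
Why: Proposed new method: acid-catalysed hydrolysis unmasks enal 21, whose carbonyl oxygen binds the boron on C10 so that C2 adds to C3 through a closed six-membered allylboration transition state with 1,3-transposition (SE2′), giving borate 22 and after hydrolysis 23; the closest known reaction types are the intermolecular allylboration of aldehydes with α,α-disubstituted allyl pinacol boronates and the acetal-unmasking intramolecular allylboration to five- to seven-membered rings, while closure of a ten-membered carbocycle in this way is without precedent. The ten-membered ring is closed by a single macrocyclisation in which C3–C2–C1–C10 are at once ring atoms and the carbon half of the transition-state ring, so the tether C4–C9 has to bridge C3 and C10 on one face of that ring in a boat-like, bicyclic transition state. C3 is set by 1,3-chirality transfer from C10: with C9 held syn to C2 (which gives the Z olefin) and C4 on the same face, the (10R)-boronate can only give the (3S)-alcohol. The step needs Z over E selectivity, which is coupled to the C3 configuration (the alternative arrangement with the methyl group syn to C2 would give the 1(10)E,3R isomer but forces the short C5–C8 link to leave C10 from the outward position), and it needs intra- over intermolecular reaction, which high dilution and the low bimolecular reactivity of hindered tertiary boronates should secure. Regioselectivity (C2 and not C10 bonds to C3) follows from the SE2′ mechanism and the positional stability of the pinacol boronate. The conditions are base-free and redox-neutral, so the butenolide with its acidic C6–H and the silyl ether should survive, and the new B–O bond pays for the strain of the medium ring.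

Step 15
Reactants: 23 macrocyclic (9S)-alcohol; 24 (2E)-2-methylbut-2-enoyl chloride
Product: 25 TBS-protected tiglate (full name in the list)
Conditions: pyridine, DMAP (10 mol%), CH2Cl2, 0 → 23 °C
Reagents that add atoms: none
Why: DMAP-catalysed acylation of the secondary allylic alcohol proceeds at oxygen, so the C3 configuration and the E geometry of the tiglate are retained.

Step 16
Reactants: 25 TBS-protected tiglate
Product: 26 primary alcohol at C13 (full name in the list)
Conditions: HF·pyridine, pyridine, THF, 0 °C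
Reagents that add atoms: none
Why: buffered HF·pyridine cleaves the primary TBS ether without opening the lactone or cleaving the tiglate.

Step 17
Reactants: 26 primary alcohol at C13
Product: 27 target
Conditions: Ac2O, pyridine, DMAP (5 mol%), CH2Cl2, 0 °C
Reagents that add atoms: acetic anhydride, CC(=O)OC(C)=O
Why: standard acetylation of the primary allylic alcohol completes the target.

**Compound list**

1 | tert-butyl(but-3-yn-1-yloxy)dimethylsilane | C#CCCO[Si](C)(C)C(C)(C)C | starting material
2 | methyl 5-[(tert-butyldimethylsilyl)oxy]pent-2-ynoate | COC(=O)C#CCCO[Si](C)(C)C(C)(C)C | intermediate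
3 | methyl (2Z)-5-[(tert-butyldimethylsilyl)oxy]-3-methylpent-2-enoate | COC(=O)/C=C(/C)CCO[Si](C)(C)C(C)(C)C | intermediate
4 | methyl (2Z)-5-bromo-3-methylpent-2-enoate | COC(=O)/C=C(/C)CCBr | intermediate
5 | (2Z)-5-bromo-3-methylpent-2-en-1-ol | OC/C=C(/C)CCBr | intermediate
6 | {[(2Z)-5-bromo-3-methylpent-2-en-1-yl]oxy}triethylsilane | CC[Si](CC)(CC)OC/C=C(/C)CCBr | intermediate
7 | 1,1-dimethoxypropan-2-one | CC(=O)C(OC)OC | starting material
8 | triethyl phosphonoacetate | CCOC(=O)CP(=O)(OCC)OCC | starting material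
9 | ethyl (2E)-4,4-dimethoxy-3-methylbut-2-enoate | CCOC(=O)/C=C(\C)C(OC)OC | intermediate
10 | (2E)-4,4-dimethoxy-3-methylbut-2-en-1-ol | OC/C=C(\C)C(OC)OC | intermediate
11 | (2E)-4,4-dimethoxy-3-methylbut-2-enal | O=C/C=C(\C)C(OC)OC | intermediate
12 | tert-butyldimethyl(prop-2-yn-1-yloxy)silane | C#CCO[Si](C)(C)C(C)(C)C | starting material
13 | (4R,5E)-1-[(tert-butyldimethylsilyl)oxy]-7,7-dimethoxy-6-methylhept-5-en-2-yn-4-ol | CC(C)(C)[Si](C)(C)OCC#C[C@H](O)/C=C(\C)C(OC)OC | intermediate
14 | bromo{(3Z)-3-methyl-5-[(triethylsilyl)oxy]pent-3-en-1-yl}magnesium (Grignard reagent from 6) | CC[Si](CC)(CC)OC/C=C(/C)CC[Mg]Br | intermediate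
15 | (5R)-2,5-dihydro-1,2-oxamagnesole chelate: Mg bonded to the C6 oxygen and to C11, chain on C7, CH2OTBS on C11 | CC[Si](CC)(CC)OC/C=C(/C)CCC1=C(CO[Si](C)(C)C(C)(C)C)[Mg]O[C@@H]1/C=C(\C)C(OC)OC | intermediate
16 | (2Z,4R,5E)-2-{[(tert-butyldimethylsilyl)oxy]methyl}-4-hydroxy-7,7-dimethoxy-6-methyl-3-{(3Z)-3-methyl-5-[(triethylsilyl)oxy]pent-3-en-1-yl}hepta-2,5-dienoic acid | CC[Si](CC)(CC)OC/C=C(/C)CC/C(=C(\CO[Si](C)(C)C(C)(C)C)C(=O)O)[C@H](O)/C=C(\C)C(OC)OC | intermediate
17 | (5R)-3-{[(tert-butyldimethylsilyl)oxy]methyl}-5-[(1E)-3,3-dimethoxy-2-methylprop-1-en-1-yl]-4-{(3Z)-3-methyl-5-[(triethylsilyl)oxy]pent-3-en-1-yl}furan-2(5H)-one | CC[Si](CC)(CC)OC/C=C(/C)CCC1=C(CO[Si](C)(C)C(C)(C)C)C(=O)O[C@@H]1/C=C(\C)C(OC)OC | intermediate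
18 | (5R)-3-{[(tert-butyldimethylsilyl)oxy]methyl}-5-[(1E)-3,3-dimethoxy-2-methylprop-1-en-1-yl]-4-[(3Z)-5-hydroxy-3-methylpent-3-en-1-yl]furan-2(5H)-one | OC/C=C(/C)CCC1=C(CO[Si](C)(C)C(C)(C)C)C(=O)O[C@@H]1/C=C(\C)C(OC)OC | intermediate
19 | (2Z)-5-[(2R)-4-{[(tert-butyldimethylsilyl)oxy]methyl}-2-[(1E)-3,3-dimethoxy-2-methylprop-1-en-1-yl]-5-oxo-2,5-dihydrofuran-3-yl]-3-methylpent-2-en-1-yl methyl carbonate | COC(=O)OC/C=C(/C)CCC1=C(CO[Si](C)(C)C(C)(C)C)C(=O)O[C@@H]1/C=C(\C)C(OC)OC | intermediate
20 | (5R)-3-{[(tert-butyldimethylsilyl)oxy]methyl}-5-[(1E)-3,3-dimethoxy-2-methylprop-1-en-1-yl]-4-[(3R)-3-methyl-3-(4,4,5,5-tetramethyl-1,3,2-dioxaborolan-2-yl)pent-4-en-1-yl]furan-2(5H)-one | C=C[C@@](C)(B1OC(C)(C)C(C)(C)O1)CCC2=C(CO[Si](C)(C)C(C)(C)C)C(=O)O[C@@H]2/C=C(\C)C(OC)OC | intermediate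
21 | (2E)-3-[(2R)-4-{[(tert-butyldimethylsilyl)oxy]methyl}-3-[(3R)-3-methyl-3-(4,4,5,5-tetramethyl-1,3,2-dioxaborolan-2-yl)pent-4-en-1-yl]-5-oxo-2,5-dihydrofuran-2-yl]-2-methylprop-2-enal | C=C[C@@](C)(B1OC(C)(C)C(C)(C)O1)CCC2=C(CO[Si](C)(C)C(C)(C)C)C(=O)O[C@@H]2/C=C(\C)C=O | intermediate
22 | pinacol borate (O–Bpin ether at C9) of 23 | CC1(C)OB(O[C@H]2C/C=C(/C)CCC3=C(CO[Si](C)(C)C(C)(C)C)C(=O)O[C@@H]3/C=C/2C)OC1(C)C | intermediate
23 | (6Z,9S,10E,11aR)-3-{[(tert-butyldimethylsilyl)oxy]methyl}-9-hydroxy-6,10-dimethyl-4,5,8,9-tetrahydrocyclodeca[b]furan-2(11aH)-one | O[C@H]1C/C=C(/C)CCC2=C(CO[Si](C)(C)C(C)(C)C)C(=O)O[C@@H]2/C=C/1C | intermediate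
24 | (2E)-2-methylbut-2-enoyl chloride (tigloyl chloride) | C/C=C(\C)C(Cl)=O | starting material
25 | (6Z,9S,10E,11aR)-3-{[(tert-butyldimethylsilyl)oxy]methyl}-6,10-dimethyl-2-oxo-2,4,5,8,9,11a-hexahydrocyclodeca[b]furan-9-yl (2E)-2-methylbut-2-enoate | C/C=C(\C)C(=O)O[C@H]1C/C=C(/C)CCC2=C(CO[Si](C)(C)C(C)(C)C)C(=O)O[C@@H]2/C=C/1C | intermediate
26 | (6Z,9S,10E,11aR)-3-(hydroxymethyl)-6,10-dimethyl-2-oxo-2,4,5,8,9,11a-hexahydrocyclodeca[b]furan-9-yl (2E)-2-methylbut-2-enoate | C/C=C(\C)C(=O)O[C@H]1C/C=C(/C)CCC2=C(CO)C(=O)O[C@@H]2/C=C/1C | intermediate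
27 | (6Z,9S,10E,11aR)-3-(acetoxymethyl)-6,10-dimethyl-2-oxo-2,4,5,8,9,11a-hexahydrocyclodeca[b]furan-9-yl (2E)-2-methylbut-2-enoate | C/C=C(\C)C(=O)O[C@H]1C/C=C(/C)CCC2=C(COC(C)=O)C(=O)O[C@@H]2/C=C/1C | target

**Step count and risks**

Total step count: 17. Longest linear sequence: 13 steps (steps 1–5, then 10–17).

Steps most likely to fail:

1. Step 14 (proposed new method). The risk is that intermolecular allylboration (oligomerisation) outruns ring closure, or that the ring closes through the arrangement that gives the E olefin. Fallback, from 6 and 12, returning at 23: the C2–C3 bond is made by a carbonylative Stille macrocyclisation, known for macrocyclic ketones and for allyl chloride/vinylstannane pairs, and C3 is then set by reduction. Ethyl but-2-ynoate is stannylcuprated (Bu3SnLi, CuBr·SMe2, THF, −78 °C; MeOH) to ethyl (2E)-3-(tributylstannyl)but-2-enoate F1, which is reduced (i-Bu2AlH) to (2E)-3-(tributylstannyl)but-2-en-1-ol F2 and oxidised (MnO2) to (2E)-3-(tributylstannyl)but-2-enal F3. Zinc–ProPhenol alkynylation of F3 with 12, as in step 9, should give (4R,5E)-1-[(tert-butyldimethylsilyl)oxy]-6-(tributylstannyl)hept-5-en-2-yn-4-ol F4. F4 is joined with 6 through Grignard reagent 14 and CO2 as in step 10 to the stannyl butenolide F5. Methanolysis (PPTS, MeOH) frees the allylic alcohol F6, and MsCl, LiCl and 2,4,6-collidine in DMF at 0 °C give the (Z)-allylic chloride F7. Under CO (3 atm) with Pd2(dba)3 and PPh3 in THF at 50 °C and high dilution, zerovalent palladium adds to the allylic chloride, CO inserts at the primary allyl terminus (this forms the C2–C3 bond with the Z olefin retained) and the tin-bound vinyl group closes the ring to the macrocyclic ketone F8. Corey–Bakshi–Shibata reduction of F8 with the (R)-methyl oxazaborolidine and catecholborane (toluene, −78 °C), in which the α-methyl alkenyl group acts as the large substituent, should give 23.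

2. Step 13. The risk is loss of facial control at C10 when the boryl–copper species adds to the Z-configured trisubstituted olefin. Fallback, from 19, returning at 23: stereocontrol by chirality transfer is given up and C3 is set by reagent-controlled reduction. With an achiral catalyst (CuCl, Xantphos, KOtBu, B2pin2, THF, 0 °C) 19 gives 20 together with its C10 epimer F9. Both are cyclised under the conditions of step 14, F9 giving the (9R)-alcohol F10, the C3 epimer of 23. The mixture of 23 and F10 is oxidised (MnO2, CH2Cl2) to the single macrocyclic ketone F8, and the Corey–Bakshi–Shibata reduction described under point 1 returns 23.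

3. Step 10. The risk is β-elimination of the silyloxy group from the alkenylmagnesium intermediate (allene formation) and slow carbometalation by the alkyl Grignard reagent. Fallback, from 11 and 6 (through 14), returning at 17: the butenolide is built by conjugate addition to an ynoate that carries no leaving group next to the metal-bearing carbon. Enal 11 is alkynylated with methyl propiolate (zinc–ProPhenol, Me2Zn) to methyl (4R,5E)-4-hydroxy-7,7-dimethoxy-6-methylhept-5-en-2-ynoate F11. Its magnesium alkoxide (i-PrMgCl) takes up the organocopper reagent made from Grignard reagent 14 and CuBr·SMe2 by syn conjugate addition at −78 °C; iodine traps the α-alkenylcopper and the (Z)-hydroxy ester lactonises on work-up to the α-iodobutenolide F12. Stille coupling with (tributylstannyl)methanol (Pd(PPh3)4, dioxane, 90 °C) gives the hydroxymethyl butenolide F13, and TBSCl/imidazole gives 17.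

**Further compounds**

F1 | step 14 | ethyl (2E)-3-(tributylstannyl)but-2-enoate | CCCC[Sn](CCCC)(CCCC)/C(C)=C/C(=O)OCC
F2 | step 14 | (2E)-3-(tributylstannyl)but-2-en-1-ol | CCCC[Sn](CCCC)(CCCC)/C(C)=C/CO
F3 | step 14 | (2E)-3-(tributylstannyl)but-2-enal | CCCC[Sn](CCCC)(CCCC)/C(C)=C/C=O
F4 | step 14 | (4R,5E)-1-[(tert-butyldimethylsilyl)oxy]-6-(tributylstannyl)hept-5-en-2-yn-4-ol | CC(C)(C)[Si](C)(C)OCC#C[C@H](O)/C=C(\C)[Sn](CCCC)(CCCC)CCCC
F5 | step 14 | (5R)-3-{[(tert-butyldimethylsilyl)oxy]methyl}-4-{(3Z)-3-methyl-5-[(triethylsilyl)oxy]pent-3-en-1-yl}-5-[(1E)-2-(tributylstannyl)prop-1-en-1-yl]furan-2(5H)-one | CC[Si](CC)(CC)OC/C=C(/C)CCC1=C(CO[Si](C)(C)C(C)(C)C)C(=O)O[C@@H]1/C=C(\C)[Sn](CCCC)(CCCC)CCCC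
F6 | step 14 | (5R)-3-{[(tert-butyldimethylsilyl)oxy]methyl}-4-[(3Z)-5-hydroxy-3-methylpent-3-en-1-yl]-5-[(1E)-2-(tributylstannyl)prop-1-en-1-yl]furan-2(5H)-one | OC/C=C(/C)CCC1=C(CO[Si](C)(C)C(C)(C)C)C(=O)O[C@@H]1/C=C(\C)[Sn](CCCC)(CCCC)CCCC
F7 | step 14 | (5R)-3-{[(tert-butyldimethylsilyl)oxy]methyl}-4-[(3Z)-5-chloro-3-methylpent-3-en-1-yl]-5-[(1E)-2-(tributylstannyl)prop-1-en-1-yl]furan-2(5H)-one | ClC/C=C(/C)CCC1=C(CO[Si](C)(C)C(C)(C)C)C(=O)O[C@@H]1/C=C(\C)[Sn](CCCC)(CCCC)CCCC
F8 | step 14 | (6Z,10E,11aR)-3-{[(tert-butyldimethylsilyl)oxy]methyl}-6,10-dimethyl-4,5,8,11a-tetrahydrocyclodeca[b]furan-2,9-dione | O=C1C/C=C(/C)CCC2=C(CO[Si](C)(C)C(C)(C)C)C(=O)O[C@@H]2/C=C/1C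
F9 | step 13 | (5R)-3-{[(tert-butyldimethylsilyl)oxy]methyl}-5-[(1E)-3,3-dimethoxy-2-methylprop-1-en-1-yl]-4-[(3S)-3-methyl-3-(4,4,5,5-tetramethyl-1,3,2-dioxaborolan-2-yl)pent-4-en-1-yl]furan-2(5H)-one | C=C[C@](C)(B1OC(C)(C)C(C)(C)O1)CCC2=C(CO[Si](C)(C)C(C)(C)C)C(=O)O[C@@H]2/C=C(\C)C(OC)OC
F10 | step 13 | (6Z,9R,10E,11aR)-3-{[(tert-butyldimethylsilyl)oxy]methyl}-9-hydroxy-6,10-dimethyl-4,5,8,9-tetrahydrocyclodeca[b]furan-2(11aH)-one | O[C@@H]1C/C=C(/C)CCC2=C(CO[Si](C)(C)C(C)(C)C)C(=O)O[C@@H]2/C=C/1C
F11 | step 10 | methyl (4R,5E)-4-hydroxy-7,7-dimethoxy-6-methylhept-5-en-2-ynoate | COC(=O)C#C[C@H](O)/C=C(\C)C(OC)OC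
F12 | step 10 | (5R)-5-[(1E)-3,3-dimethoxy-2-methylprop-1-en-1-yl]-3-iodo-4-{(3Z)-3-methyl-5-[(triethylsilyl)oxy]pent-3-en-1-yl}furan-2(5H)-one | CC[Si](CC)(CC)OC/C=C(/C)CCC1=C(I)C(=O)O[C@@H]1/C=C(\C)C(OC)OC
F13 | step 10 | (5R)-5-[(1E)-3,3-dimethoxy-2-methylprop-1-en-1-yl]-3-(hydroxymethyl)-4-{(3Z)-3-methyl-5-[(triethylsilyl)oxy]pent-3-en-1-yl}furan-2(5H)-one | CC[Si](CC)(CC)OC/C=C(/C)CCC1=C(CO)C(=O)O[C@@H]1/C=C(\C)C(OC)OC
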